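**Assumption:** The target as drawn has no stereocentres (it is achiral), so "single enantiomer" does not apply. The chain sits on C8, next to the ring oxygen, as in the SMILES. Compound **10** carries one transient racemic stereocentre, which is destroyed in Step 8.

## Retrosynthetic overview
- The target comes from global debenzylation of a tetra-O-benzyl isoflavone.
- The chromone ring is closed last. It comes from a biomimetic Tl(III)-mediated 1,2-aryl shift of a 2'-hydroxychalcone, in the spirit of isoflavone synthase, followed by acetal cyclisation. This avoids the usual deoxybenzoin/DMF or 3-iodochromone Suzuki routes.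
- The chalcone comes from Claisen–Schmidt condensation of an A-ring acetophenone that already carries the C8 chain, with 2,4-bis(benzyloxy)benzaldehyde.
- The whole 3-hydroxy-3-methylbutyl chain is delivered by B-alkyl Suzuki coupling of an aryl iodide with the 9-BBN adduct of 2-methylbut-3-en-2-ol. This avoids a late prenyl hydration, which would risk chromane formation.
- Ring order: arene A is iodinated and the chain attached; ring B is joined by aldol; ring C is formed last.

## Route

**Step 1**
Reactants: **1** 2',4',6'-trihydroxyacetophenone (phloroacetophenone)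
Product: **2** 1-(2,4,6-trihydroxy-3-iodophenyl)ethanone
Conditions: NIS (1.0 equiv), MeCN, −10 °C → rt, dark
Reagents that add atoms: N-iodosuccinimide, O=C1CCC(=O)N1I (I stays in the product)
Why: Electrophilic aromatic iodination of the symmetric phloroglucinol ring gives one mono-iodide, because C3 and C5 are equivalent. The iodine marks the future C8 and sets the regiochemistry of the chain.

**Step 2**
Reactants: **2**
Product: **3** 1-[4,6-bis(benzyloxy)-2-hydroxy-3-iodophenyl]ethanone
Conditions: BnBr (2.1 equiv), K2CO3, acetone, reflux
Reagents that add atoms: benzyl bromide, BrCc1ccccc1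
Why: Williamson etherification. The 4-OH is the most acidic and the 6-OH is unhindered. The 2-OH is flanked by the acetyl group and the iodine and is H-bonded to the carbonyl, so it stays free. That free 2-OH becomes the ring oxygen at C8a, and the benzylated 6-OH becomes 5-OBn.

**Step 3**
Reactants: **4** 2-methylbut-3-en-2-ol
Product: **5** 9-BBN alkylborane with the tertiary OH capped as its 9-BBN borinate, 9-[3-methyl-3-(9-BBN-oxy)butyl]-9-BBN
Conditions: 9-BBN (2.1 equiv), THF, 0 °C → rt, 4 h
Reagents that add atoms: 9-borabicyclo[3.3.1]nonane, B1C2CCCC1CCC2 (two units stay in the product)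
Why: Hydroboration of the terminal vinyl group puts boron on the terminal carbon with essentially complete selectivity. The first equivalent of 9-BBN caps the tertiary OH with loss of H2, and the O–B bond is cleaved in the aqueous basic medium of Step 4.

**Step 4**
Reactants: **3** and **5**
Product: **6** 1-[4,6-bis(benzyloxy)-2-hydroxy-3-(3-hydroxy-3-methylbutyl)phenyl]ethanone
Conditions: Pd(dppf)Cl2 (10 mol%), K3PO4 (4 equiv), THF/H2O 10:1, 65 °C
Reagents that add atoms: none (the chain comes from **5**)
Why: B-alkyl Suzuki–Miyaura coupling transfers the primary alkyl group from boron, not the cyclooctyl ring carbons. The chain is installed whole as the saturated tertiary alcohol, so no hydration is needed.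

**Step 5**
Reactants: **7** 2,4-dihydroxybenzaldehyde
Product: **8** 2,4-bis(benzyloxy)benzaldehyde
Conditions: BnBr (2.4 equiv), K2CO3, KI (cat.), acetone, reflux
Reagents that add atoms: benzyl bromide, BrCc1ccccc1
Why: Williamson bis-O-benzylation. Benzyl ethers are compatible with the later oxidation and can be removed by hydrogenolysis without acid.

**Step 6**
Reactants: **6** and **8**
Product: **9** (E)-2'-hydroxy-3'-(3-hydroxy-3-methylbutyl)-4',6',2,4-tetrakis(benzyloxy)chalcone
Conditions: 50% aq KOH, EtOH, rt, 48–72 h
Reagents that add atoms: none
Why: Claisen–Schmidt (aldol) condensation with dehydration gives the thermodynamically preferred E-enone. The only geometric element is the E double bond, which is erased in Step 7.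

**Step 7**
Reactants: **9**
Product: **10** 1-aryl-2-[2,4-bis(benzyloxy)phenyl]-3,3-dimethoxypropan-1-one (racemic acetal)
Conditions: Tl(NO3)3·3H2O (1.3 equiv), HC(OMe)3/MeOH (1:1), rt, 2 h
Reagents that add atoms: methanol, CO; trimethyl orthoformate, COC(OC)OC (two OMe groups end up in the acetal)
Why: Oxidative 1,2-aryl migration (Tl(III) oxythallation, then phenonium-type shift), the same skeletal change that isoflavone synthase makes. The electron-rich 2,4-dialkoxyphenyl group migrates readily, and the former β-carbon is trapped as the dimethyl acetal. The new stereocentre is racemic and is destroyed in Step 8.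

**Step 8**
Reactants: **10**
Product: **11** 5,7,2',4'-tetrakis(benzyloxy)-8-(3-hydroxy-3-methylbutyl)isoflavone
Conditions: p-TsOH·H2O (0.2 equiv), MeOH/CH2Cl2, 40 °C, 3 h
Reagents that add atoms: none (2 MeOH are lost)
Why: Acid-catalysed oxocarbenium formation, attack by the free 2'-OH (6-exo ring closure), then E1cB loss of MeOH through the doubly activated C3–H gives the 2,3-double bond (C2–H chromone). Mild acid at 40 °C leaves the tertiary alcohol untouched, and the 7-OBn group blocks chromane formation.

**Step 9**
Reactants: **11**
Product: **12** 2,3-dehydrokievitone hydrate (target)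
Conditions: H2 (1 atm), 10% Pd/C, THF/EtOH, rt, monitored to about 3 h
Reagents that add atoms: none (only H is added)
Why: Hydrogenolytic O-debenzylation of all four benzyl ethers; no acid is involved, so the tertiary alcohol survives. The chromone C2=C3 bond is kept by running at 1 atm and stopping on consumption of the starting material. No stereocentres are formed.

## Checks performed
- **Ring and substituent mapping:** 2'-OH of **6** becomes O1/C8a. The 3'-chain becomes the 8-chain. 4'-OBn becomes 7-OR. 6'-OBn becomes 5-OR. The aldehyde ring becomes the 2',4'-dihydroxyphenyl at C3. Compound **11** matches the target SMILES once the Bn groups are replaced by H.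
- **Atom balance:** 6 + 8 → 9 + H2O; 9 + 2 MeOH → 10 + 2 H+ (+ Tl(I)); 10 → 11 + 2 MeOH; 11 + 4 H2 → 12 + 4 toluene. All balance.
- **Functional-group survival:** Benzyl ethers survive Steps 1–8. The tertiary alcohol survives the base, mild acid, Tl(III) and H2 conditions. The 2'-OH is free only where it is needed for ring closure.
- **Stereocentres:** The target has none. The only stereo-element, the E alkene in **9**, and the racemic stereocentre in **10** are both lost by Step 8.

## Compound list
| # | Name | SMILES | Role |
|---|---|---|---|
| 1 | 2',4',6'-Trihydroxyacetophenone | CC(=O)c1c(O)cc(O)cc1O | starting material |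
| 2 | 1-(2,4,6-Trihydroxy-3-iodophenyl)ethanone | CC(=O)c1c(O)cc(O)c(I)c1O | intermediate |
| 3 | 1-[4,6-Bis(benzyloxy)-2-hydroxy-3-iodophenyl]ethanone | CC(=O)c1c(OCc2ccccc2)cc(OCc2ccccc2)c(I)c1O | intermediate |
| 4 | 2-Methylbut-3-en-2-ol | C=CC(C)(C)O | starting material |
| 5 | 9-[3-Methyl-3-(9-BBN-oxy)butyl]-9-BBN | CC(C)(OB1C2CCCC1CCC2)CCB1C2CCCC1CCC2 | intermediate (reagent) |
| 6 | 1-[4,6-Bis(benzyloxy)-2-hydroxy-3-(3-hydroxy-3-methylbutyl)phenyl]ethanone | CC(=O)c1c(OCc2ccccc2)cc(OCc2ccccc2)c(CCC(C)(C)O)c1O | intermediate |
| 7 | 2,4-Dihydroxybenzaldehyde | O=Cc1ccc(O)cc1O | starting material |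
| 8 | 2,4-Bis(benzyloxy)benzaldehyde | O=Cc1ccc(OCc2ccccc2)cc1OCc1ccccc1 | intermediate |
| 9 | (E)-Tetrakis(benzyloxy)-2'-hydroxy-3'-(3-hydroxy-3-methylbutyl)chalcone | CC(C)(O)CCc1c(OCc2ccccc2)cc(OCc2ccccc2)c(C(=O)/C=C/c2ccc(OCc3ccccc3)cc2OCc2ccccc2)c1O | intermediate |
| 10 | 3,3-Dimethoxy-1,2-diarylpropan-1-one (racemic) | CC(C)(O)CCc1c(OCc2ccccc2)cc(OCc2ccccc2)c(C(=O)C(c2ccc(OCc3ccccc3)cc2OCc2ccccc2)C(OC)OC)c1O | intermediate |
| 11 | 5,7,2',4'-Tetrakis(benzyloxy)-8-(3-hydroxy-3-methylbutyl)isoflavone | CC(C)(O)CCc1c(OCc2ccccc2)cc(OCc2ccccc2)c2c(=O)c(-c3ccc(OCc4ccccc4)cc3OCc3ccccc3)coc12 | intermediate |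
| 12 | 2,3-Dehydrokievitone hydrate | CC(C)(O)CCc1c(O)cc(O)c2c(=O)c(-c3ccc(O)cc3O)coc12 | target |

## Totals
Total steps: 9 (three converge branches: Steps 3, 5 and the main chain). Longest linear sequence: 7 steps (Steps 1, 2, 4, 6, 7, 8, 9 from phloroacetophenone).

## Three steps most likely to fail
1. **Step 7, Tl(III) oxidative aryl shift.** The very electron-rich, trioxygenated A-ring could be over-oxidised, or flavanone/aurone side products could form.
   Fallback (different approach): convert **6** to its enaminone with DMF-DMA, cyclise with I2 to the 3-iodochromone, then Suzuki-couple with 2,4-bis(benzyloxy)phenylboronic acid.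
2. **Step 4, B-alkyl Suzuki coupling.** The aryl iodide is di-ortho-substituted and bears a free phenol, and the borane carries a tertiary alcohol.
   Fallback (different approach): O-allylate the 2'-OH of the dibenzyl acetophenone and run a Claisen rearrangement to the 3'-allyl compound. Then do cross-metathesis with 2-methylbut-2-ene to give the prenyl group, and a Mukaiyama hydration on the O-protected phenol to give the hydrate chain.
3. **Step 2, selective 4,6-dibenzylation.** The hindered 2-OH may also be benzylated, giving the wrong regioisomer and wrong ring closure.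
   Fallback (different approach): start from the known 2'-hydroxy-4',6'-bis(benzyloxy)acetophenone and introduce the chain at C3' by phenol-directed ortho functionalisation, for example the Claisen route above, so that regiochemistry is set by the [3,3] shift rather than by steric selectivity.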